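**Strategy.** The route rests on disconnecting the C11–C12 bond. The unit O–C12–C11–C9(H)–C8=C17 on ring B is a 4-penten-1-ol, the retron of a nickel-catalysed diene–aldehyde homoallylation. One operation should join a flat ring-B diene (exocyclic methylenes on C8 and C9, C6 ketone in place, no C9 stereocentre, no side chain) to a five-carbon aldehyde. It should form C11–C12, place H on C9 from the α face, set the C12 carbinol and reveal the C8=C17 alkene β,γ to the ketone without base. The diene comes from (+)-sclareolide. The aldehyde carries C12–C16 with nitrogen masked as a nitrile, so the imide is closed afterwards under neutral conditions.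

Key step: step 8

Remark on the chemistry: labdane numbering is used (ring A = C1–C5 and C10, ring B = C5–C10, side chain C11–C12, imide C13–C16, exocyclic methylene C17). The SMILES is read as 2α (equatorial) Cl, 5α-H, 9α-H, 10β-CH3, 12S, 13R. (+)-Sclareolide and 4-oxobutanenitrile are taken as commercial.

Step 1
Reactants: 1 (+)-sclareolide
Product: 2 2α-chlorosclareolide
Conditions: N-chloro-N-tert-butyl-3,5-bis(trifluoromethyl)benzamide (1.0 equiv), Cs2CO3, PhH, visible light, 55 °C
Reagents that add atoms: N-chloro-N-tert-butyl-3,5-bis(trifluoromethyl)benzamide, CC(C)(C)N(Cl)C(=O)c1cc(cc(c1)C(F)(F)F)C(F)(F)F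
Why: Amidyl-radical C–H chlorination (radical chain): the electron-poor amidyl radical should abstract the most accessible methylene hydrogen remote from the lactone (C2), and chlorine is delivered to the equatorial α face away from the axial C4 and C10 methyls, which sets C2.

Step 2
Reactants: 2 2α-chlorosclareolide
Product: 3 2α-chloro-8α-hydroxy C12 methyl ketone
Conditions: MeLi (1.1 equiv), THF, −78 °C; then H2O
Reagents that add atoms: methyllithium, [Li]C
Why: Mono-addition of an organolithium to the γ-lactone: the lithium hemiketal alkoxide is stable at low temperature and opens to the methyl ketone only on work-up, so over-addition is avoided and no stereocentre changes.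

Step 3
Reactants: 3 2α-chloro-8α-hydroxy C12 methyl ketone
Product: 4 2α-chloro-8α-hydroxy C11 acetate
Conditions: mCPBA, TFA (cat.), CH2Cl2, 0 °C to rt
Reagents that add atoms: mCPBA, OOC(=O)c1cccc(Cl)c1
Why: Baeyer–Villiger oxidation: the primary alkyl group (C11) migrates in preference to methyl, so C11 now carries an acetoxy leaving group and the former lactone carbon is excised from the skeleton.

Step 4
Reactants: 4 2α-chloro-8α-hydroxy C11 acetate
Product: 5 2α-chloro-7,8-ene C11 acetate
Conditions: TfOH (10 mol %), CH2Cl2, −40 °C; then Et3N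
Reagents that add atoms: none
Why: Acid-catalysed E1 dehydration under kinetic control: the C8 cation should lose the axial C7 proton (as in acid-terminated polyene cyclisations) rather than the hindered C9 proton, giving mainly the trisubstituted 7,8-alkene, with any exocyclic isomer drawn into the same product by reprotonation.

Step 5
Reactants: 5 2α-chloro-7,8-ene C11 acetate
Product: 6 2α-chloro-6-oxo-7,8-ene C11 acetate
Conditions: CrO3, 3,5-dimethylpyrazole, CH2Cl2, −20 °C
Reagents that add atoms: chromium trioxide, O=[Cr](=O)=O
Why: Allylic oxidation with the CrO3–3,5-dimethylpyrazole complex: the only allylic methylene (C6) is oxidised to the conjugated enone, and C5 and C9 keep their configuration.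

Step 6
Reactants: 6 2α-chloro-6-oxo-7,8-ene C11 acetate
Product: 8 2α-chloro-6-oxo-8(17),9(11)-diene, via linear dienone 7 (not isolated)
Conditions: KOtBu (3 equiv), THF/t-BuOH, 0 °C, slow addition of 6; then inverse quench into AcOH/THF, −78 °C
Reagents that add atoms: none
Why: Vinylogous E1cB elimination of acetate (γ-deprotonation at C9) gives dienone 7, whose C17 methyl is deprotonated to the cross-conjugated trienolate; kinetic α-protonation at C7 (deconjugation through the extended enolate) then gives the 8(17),9(11)-diene with the ketone out of conjugation, and the equatorial C2 chloride has no antiperiplanar hydrogen for E2.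

Step 7
Reactants: 9 4-oxobutanenitrile
Product: 11 (S)-3-formyl-4-(triethylsilyloxy)butanenitrile, via hydroxy aldehyde 10 (not isolated)
Conditions: (R)-α,α-diphenylprolinol trimethylsilyl ether (10 mol %), aq. HCHO, pH 7 phosphate buffer, toluene, rt; extraction; then TESOTf, 2,6-lutidine, CH2Cl2, −78 °C
Reagents that add atoms: formaldehyde, C=O; triethylsilyl triflate, CC[Si](CC)(CC)OS(=O)(=O)C(F)(F)F
Why: Enamine-catalysed α-hydroxymethylation (organocatalytic aldol with formaldehyde): the diphenyl(silyloxy)methyl group of the (R)-catalyst shields one enamine face, so formaldehyde should add to give the (S)-aldehyde (future C13), which is silylated at once to prevent dehydration.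

Step 8
Reactants: 8 2α-chloro-6-oxo-8(17),9(11)-diene; 11 (S)-3-formyl-4-(triethylsilyloxy)butanenitrile (1.5 equiv)
Product: 13 (12S,13S)-C12/C16 diol C15 nitrile, via silyl ether adduct 12 (not isolated)
Conditions: Ni(acac)2 (10 mol %), Et3B (2.4 equiv), THF, rt, N2; then AcOH/THF/H2O (3:1:1), rt
Reagents that add atoms: none
Why: Zerovalent nickel (from Ni(acac)2 and Et3B) binds the s-cis diene of 8 on the α face, opposite the axial C10 methyl, and undergoes oxidative cyclisation with the Et3B-activated aldehyde to an allyl(alkoxy)nickel; ethyl transfer from boron, β-hydride elimination and reductive elimination then deliver H to C9 on the nickel-bearing face, which is the known nickel-catalysed, triethylborane-promoted homoallylation of aldehydes with 1,3-dienes (H and C(OH)R added 1,2 across one diene C=C). No ring of the product is closed; only the transient five-membered oxanickelacycle (Ni–O–C12–C11–C9) forms by oxidative cyclisation. C9 is set by the substrate (α-face nickel, so the C11 arm ends β and equatorial); C12 is set by the nickelacycle, in which C13 lies trans to the bulky C10 (the usual 1,3-anti outcome), and the Felkin–Anh preference of 11 with CH2OSiEt3 as the large group points the same way (matched case). The step needs bond formation at C11 and not at C17: C9 carries the electron-releasing quaternary alkyl group whereas C8 carries the inductively withdrawing CH2C(=O) arm, so C9=C11 is the more nucleophilic alkene, and on the α face both termini are similarly accessible. With Et3B the aldehyde should react in preference to the hindered C6 ketone, and the neutral medium should leave the β,γ-enone and the C2 chloride untouched; the mild acid work-up removes the primary triethylsilyl ether.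

Step 9
Reactants: 13 (12S,13S)-C12/C16 diol C15 nitrile
Product: 14 (12S,13S)-C12/C16 diol C15 primary amide
Conditions: PtH(PMe2OH)(PMe2O)2H (2 mol %), EtOH/H2O (4:1), 70 °C
Reagents that add atoms: water, O
Why: Platinum-catalysed nitrile hydration (phosphinito-assisted delivery of water to the coordinated nitrile) gives the primary amide at neutral pH, so the β,γ-enone, the chloride and C13 are not exposed to acid or base.

Step 10
Reactants: 14 (12S,13S)-C12/C16 diol C15 primary amide
Product: 17 Haterumaimide G, via amido aldehyde 15 (not isolated), via N-acyl hemiaminal 16 (not isolated)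
Conditions: TEMPO (20 mol %), PhI(OAc)2 (2.5 equiv), CH2Cl2, rt
Reagents that add atoms: none
Why: Nitroxyl-catalysed oxidation: the oxoammonium salt oxidises the primary C16 alcohol selectively, the aldehyde is trapped by the amide nitrogen (5-exo) as hemiaminal 16, and its more hydridic C–H is oxidised again to the imide, while the hindered secondary C12 carbinol should react much more slowly and C12 and C13 stay untouched.

**Compound list**

1 | (+)-sclareolide (trans-fused lactone; 5α-H, 9α-H, 10β-CH3, 8β-CH3, 8α-O) | O=C1C[C@H]2[C@](C)(O1)CC[C@H]3C(C)(C)CCC[C@]23C | starting material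
2 | 2α-chlorosclareolide (equatorial Cl on C2) | O=C1C[C@H]2[C@](C)(O1)CC[C@H]3C(C)(C)C[C@H](Cl)C[C@]23C | intermediate
3 | 2α-chloro-8α-hydroxy C12 methyl ketone (C9β–CH2–C(=O)CH3, 8β-CH3) | CC(=O)C[C@H]1[C@](C)(O)CC[C@H]2C(C)(C)C[C@H](Cl)C[C@]12C | intermediate
4 | 2α-chloro-8α-hydroxy C11 acetate (C9β–CH2OAc) | CC(=O)OC[C@H]1[C@](C)(O)CC[C@H]2C(C)(C)C[C@H](Cl)C[C@]12C | intermediate
5 | 2α-chloro-7,8-ene C11 acetate (9α-H) | CC(=O)OC[C@H]1C(C)=CC[C@H]2C(C)(C)C[C@H](Cl)C[C@]12C | intermediate
6 | 2α-chloro-6-oxo-7,8-ene C11 acetate (9α-H) | CC(=O)OC[C@H]1C(C)=CC(=O)[C@H]2C(C)(C)C[C@H](Cl)C[C@]12C | intermediate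
7 | 2α-chloro-6-oxo-7,9(11)-diene (linear dienone) | C=C1C(C)=CC(=O)[C@H]2C(C)(C)C[C@H](Cl)C[C@]12C | intermediate
8 | 2α-chloro-6-oxo-8(17),9(11)-diene (exocyclic methylenes on C8 and C9) | C=C1CC(=O)[C@H]2C(C)(C)C[C@H](Cl)C[C@]2(C)C1=C | intermediate
9 | 4-oxobutanenitrile | N#CCCC=O | starting material
10 | (S)-3-formyl-4-hydroxybutanenitrile | O=C[C@H](CO)CC#N | intermediate
11 | (S)-3-formyl-4-(triethylsilyloxy)butanenitrile | O=C[C@H](CO[Si](CC)(CC)CC)CC#N | intermediate
12 | (12S,13S) adduct with C12–OH, C16–OSiEt3 and C15 nitrile | C=C1CC(=O)[C@H]2C(C)(C)C[C@H](Cl)C[C@]2(C)[C@H]1C[C@H](O)[C@H](CO[Si](CC)(CC)CC)CC#N | intermediate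
13 | (12S,13S)-C12/C16 diol C15 nitrile | C=C1CC(=O)[C@H]2C(C)(C)C[C@H](Cl)C[C@]2(C)[C@H]1C[C@H](O)[C@H](CO)CC#N | intermediate
14 | (12S,13S)-C12/C16 diol C15 primary amide | C=C1CC(=O)[C@H]2C(C)(C)C[C@H](Cl)C[C@]2(C)[C@H]1C[C@H](O)[C@H](CO)CC(N)=O | intermediate
15 | (12S,13R)-C16 aldehyde C15 primary amide | C=C1CC(=O)[C@H]2C(C)(C)C[C@H](Cl)C[C@]2(C)[C@H]1C[C@H](O)[C@H](C=O)CC(N)=O | intermediate
16 | C16 N-acyl hemiaminal (5-hydroxypyrrolidin-2-one, both C16 epimers) | C=C1CC(=O)[C@H]2C(C)(C)C[C@H](Cl)C[C@]2(C)[C@H]1C[C@H](O)[C@H]1CC(=O)NC1O | intermediate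
17 | Haterumaimide G | C=C1CC(=O)[C@H]2C(C)(C)C[C@H](Cl)C[C@]2(C)[C@H]1C[C@H](O)[C@H]1CC(=O)NC1=O | target

Total step count: 10. Longest linear sequence: 9 steps (steps 1–6, 8, 9, 10).

**Steps most likely to fail**

Step 8. The aldehyde may bond to the C17 terminus instead of C11 (loss of regiocontrol in the oxidative cyclisation), or nickel hydride may move the diene into conjugation with the ketone. The fallback sets out from 6 and comes back to the route at 12. Kinetic γ-deprotonation of 6 at the exposed C17 methyl (KHMDS, THF, −78 °C) and inverse AcOH quench should give the deconjugated 2α-chloro-6-oxo-8(17)-ene C11 acetate F1 with 9α-H retained. Neutral transesterification (immobilised Candida antarctica lipase B, n-BuOH, MTBE) gives the primary alcohol F2, and PPh3, I2 and imidazole give the primary iodide F3. The alkylchromium reagent made from F3 with CrCl2 (divalent chromium) and catalytic cobalt phthalocyanine Co(C32H16N8) in DMF adds only to the aldehyde of 11 (Nozaki–Hiyama-type addition, ketone tolerated). C12 is then set by Felkin–Anh control alone, giving 12.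

Step 6. Free dienone 7 may oligomerise by conjugate addition of the trienolate, or the diene may slip back into conjugation during the quench. The fallback sets out from 6 and comes back at 8. DBU in CH2Cl2 at 0 °C eliminates acetic acid to give dienone 7, which is isolated. Soft enolisation at the C17 methyl (TBSOTf, Et3N, CH2Cl2, 0 °C) gives the cross-conjugated C6 tert-butyldimethylsilyl trienol ether F4, which can be purified. Buffered fluoride (TBAF, AcOH, THF, −78 °C) then protonates C7 kinetically to give 8.

Step 10. The oxoammonium salt may also oxidise the C12 carbinol, or the oxidation may stall at hemiaminal 16. The fallback sets out from 14 and comes back at 17. Exhaustive oxidation with the periodinane DMP (1,1,1-triacetoxy-1,1-dihydro-1,2-benziodoxol-3(1H)-one; NaHCO3, CH2Cl2) gives the C12-oxo imide F5, in which C13 epimerises freely. Asymmetric transfer hydrogenation with RuCl(p-cymene)[(S,S)-TsDPEN] (or its enantiomer, chosen for the 12S carbinol) in HCO2H/Et3N under dynamic kinetic resolution should reduce only the activated C12 ketone. It should funnel both C13 epimers into 17.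

Further compounds
F1 | step 8 | 2α-chloro-6-oxo-8(17)-ene C11 acetate (9α-H) | C=C1CC(=O)[C@H]2C(C)(C)C[C@H](Cl)C[C@]2(C)[C@H]1COC(C)=O
F2 | step 8 | 2α-chloro-6-oxo-8(17)-ene C11 alcohol (9α-H) | C=C1CC(=O)[C@H]2C(C)(C)C[C@H](Cl)C[C@]2(C)[C@H]1CO
F3 | step 8 | 2α-chloro-6-oxo-8(17)-ene C11 iodide (9α-H) | C=C1CC(=O)[C@H]2C(C)(C)C[C@H](Cl)C[C@]2(C)[C@H]1CI
F4 | step 6 | 2α-chloro-6-(tert-butyldimethylsilyloxy)-6,8(17),9(11)-triene | C=C1C=C(O[Si](C)(C)C(C)(C)C)[C@H]2C(C)(C)C[C@H](Cl)C[C@]2(C)C1=C
F5 | step 10 | C12-oxo imide (C13 labile) | C=C1CC(=O)[C@H]2C(C)(C)C[C@H](Cl)C[C@]2(C)[C@H]1CC(=O)C1CC(=O)NC1=O
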